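**Retrosynthetic overview**
1. The target comes from allylic alcohol 18. The C3–O bond is made with singlet oxygen, which also moves the alkene to C4=C18. Both oxygenated carbons are then taken to the 2,3-dione, which enolises to the diosphenol, and the tert-butyl ester is cleaved.
2. The side chain is built by HWE olefination of a methyl ketone. The quaternary C9 comes from hydrogen-atom-transfer Giese addition of the 9-methylidene decalin 13 to methyl vinyl ketone.
3. Ring B is formed second, by nickel-catalysed reductive alkyne–dienone cyclisation of 12. This makes C9–C10 and fixes the cis fusion.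
4. C7 and C8 come from allenylindium addition to aldehyde 5, followed by Mitsunobu inversion with acetic acid, which forms the C7–O bond.
5. Ring A comes first, from 2,3-dimethylcyclohexenone: CBS reduction, vinyl ether exchange and Claisen rearrangement (sets C5), later allylic oxidation and dehydrogenation.

Assumption: decalin intermediates carry clerodane numbering (ring A C1–C5/C10; ring B C5–C10; C17 on C8; C18 on C4; C19 on C5; C20 on C9; chain C11–C16), and 2,3-dimethylcyclohex-2-en-1-one is taken as commercial.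

**Step 1**
Reactants: 1 2,3-dimethylcyclohex-2-en-1-one
Product: 2 (1R)-2,3-dimethylcyclohex-2-en-1-ol
Conditions: (S)-Me-CBS oxazaborolidine [(S)-1-methyl-3,3-diphenylhexahydropyrrolo[1,2-c][1,3,2]oxazaborole] (10 mol %), BH3·SMe2, THF, −20 °C; MeOH quench
Reagents that add atoms: none
Why: Corey–Bakshi–Shibata reduction, in which the catalyst–borane complex binds the ketone away from the larger alkenyl flank and delivers hydride to one face, setting the carbinol carbon (future C3) as R.

**Step 2**
Reactants: 2 (1R)-2,3-dimethylcyclohex-2-en-1-ol; 3 butyl vinyl ether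
Product: 5 2-[(1R)-1,2-dimethylcyclohex-2-en-1-yl]acetaldehyde, via allyl vinyl ether 4 (not isolated)
Conditions: Pd(OCOCF3)2 (2 mol %), 4,7-diphenyl-1,10-phenanthroline (2 mol %), Et3N (cat.), neat 3, 75 °C; then xylenes, 140 °C, sealed tube
Reagents that add atoms: none
Why: Palladium-catalysed vinyl ether exchange forms the C3–O–vinyl bond, and the Claisen rearrangement then delivers the two-carbon unit suprafacially on the ring face that carried oxygen, so the C3 configuration is transferred to quaternary C5 while the C3=C4 alkene and the C7 aldehyde appear.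

**Step 3**
Reactants: 6 (2R)-but-3-yn-2-ol
Product: 7 (2R)-but-3-yn-2-yl methanesulfonate
Conditions: MsCl, Et3N, CH2Cl2, −78 → 0 °C
Reagents that add atoms: methanesulfonyl chloride, CS(=O)(=O)Cl
Why: O-Sulfonylation of a secondary alcohol, which does not touch the stereocentre.

**Step 4**
Reactants: 5 2-[(1R)-1,2-dimethylcyclohex-2-en-1-yl]acetaldehyde; 7 (2R)-but-3-yn-2-yl methanesulfonate
Product: 9 (2R,3S)-1-[(1R)-1,2-dimethylcyclohex-2-en-1-yl]-3-methylpent-4-yn-2-ol, via allenylindium reagent 8 (not isolated)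
Conditions: Pd(dppf)Cl2 (5 mol %), InI (1.4 equiv), THF/HMPA 3:1, rt
Reagents that add atoms: none
Why: Marshall propargylation, in which zerovalent palladium opens the mesylate anti (SN2′), monovalent indium takes over the allenyl group, and the axially chiral reagent adds to the aldehyde through a closed SE2′ transition state to give the anti adduct, setting C8 (S) and C7 (R).

**Step 5**
Reactants: 9 (2R,3S)-1-[(1R)-1,2-dimethylcyclohex-2-en-1-yl]-3-methylpent-4-yn-2-ol
Product: 10 (2S,3S)-1-[(1R)-1,2-dimethylcyclohex-2-en-1-yl]-3-methylpent-4-yn-2-yl acetate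
Conditions: AcOH, PPh3, DIAD, toluene, 0 °C → rt
Reagents that add atoms: acetic acid, CC(=O)O
Why: Mitsunobu esterification, in which acetate displaces the oxyphosphonium group by SN2, forming the C7–O bond with inversion to the required 7S (syn to C8) and installing the acetate in the same operation.

**Step 6**
Reactants: 10 (2S,3S)-1-[(1R)-1,2-dimethylcyclohex-2-en-1-yl]-3-methylpent-4-yn-2-yl acetate
Product: 11 (2S,3S)-1-[(1R)-1,2-dimethyl-4-oxocyclohex-2-en-1-yl]-3-methylpent-4-yn-2-yl acetate
Conditions: Rh2(cap)4 (dirhodium tetrakis(caprolactamate), 1 mol %), t-BuOOH (5 equiv), K2CO3 (0.5 equiv), CH2Cl2, rt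
Reagents that add atoms: tert-butyl hydroperoxide, CC(C)(C)OO
Why: Radical allylic C–H oxidation, where C2 is the only ring methylene allylic to C3=C4 (C5 is quaternary), so the 4-methyl-3-en-2-one forms and no stereocentre is touched.

**Step 7**
Reactants: 11 (2S,3S)-1-[(1R)-1,2-dimethyl-4-oxocyclohex-2-en-1-yl]-3-methylpent-4-yn-2-yl acetate
Product: 12 (2S,3S)-1-[(1S)-1,2-dimethyl-4-oxocyclohexa-2,5-dien-1-yl]-3-methylpent-4-yn-2-yl acetate
Conditions: IBX (2.5 equiv), 4-methoxypyridine N-oxide, DMSO, 25–40 °C
Reagents that add atoms: none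
Why: IBX dehydrogenation of a ketone through its enol, which can only create C1=C10, and the quaternary C5 blocks aromatisation (the descriptor at C5 changes by priority only).

**Step 8**
Reactants: 12 (2S,3S)-1-[(1S)-1,2-dimethyl-4-oxocyclohexa-2,5-dien-1-yl]-3-methylpent-4-yn-2-yl acetate
Product: 13 (5S,7S,8S,10R)-7-acetoxy-4,5,8-trimethyl-9-methylidene-cis-decal-3-en-2-one (5-Me/H-10/OAc β; 8-Me α)
Conditions: Ni(cod)2 (10 mol %), PBu3 (20 mol %), Et3B (3 equiv), MeOH/THF 8:1, 50 °C, 0.01 M
Reagents that add atoms: none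
Why: Montgomery-type reductive alkyne–enone cyclisation, in which zerovalent nickel couples the alkyne with the unsubstituted enone arm, methanol protonates the nickel enolate and an ethyl group of Et3B supplies the vinyl hydrogen; the tether reaches C10 only on the face bearing C6, so the fusion is cis (H-10 syn to C19), through a chair-like transition state with OAc and C17 equatorial.

**Step 9**
Reactants: 13 (5S,7S,8S,10R)-7-acetoxy-4,5,8-trimethyl-9-methylidene-cis-decal-3-en-2-one; 14 methyl vinyl ketone
Product: 15 (5S,7S,8S,9R,10R)-7-acetoxy-4,5,8,9-tetramethyl-9-(3-oxobutyl)-cis-decal-3-en-2-one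
Conditions: Fe(acac)3 (30 mol %), PhSiH3 (2.5 equiv), 14 (3 equiv), EtOH, 60 °C
Reagents that add atoms: none
Why: Iron-hydride hydrogen atom transfer followed by Giese addition (reductive olefin coupling), in which H adds to the CH2 terminus to make C20 and the planar tertiary C9 radical is trapped on the β face because axial C4 covers the α face, setting C9 (chain β, methyl α), while the conjugated ring A alkene is inert.

**Step 10**
Reactants: 15 (5S,7S,8S,9R,10R)-7-acetoxy-4,5,8,9-tetramethyl-9-(3-oxobutyl)-cis-decal-3-en-2-one; 16 tert-butyl 2-(diethoxyphosphoryl)acetate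
Product: 17 tert-butyl (5S,7S,8S,9R,10R,13E)-7-acetoxy-2-oxocleroda-3,13-dien-15-oate
Conditions: 16 (2 equiv), NaH, THF, 0 → 40 °C; chromatographic removal of the minor Z isomer
Reagents that add atoms: none
Why: Horner–Wadsworth–Emmons olefination, where the unhindered methyl ketone reacts ahead of the hindered conjugated ring ketone and the stabilised phosphonate favours the E enoate.

**Step 11**
Reactants: 17 tert-butyl (5S,7S,8S,9R,10R,13E)-7-acetoxy-2-oxocleroda-3,13-dien-15-oate
Product: 18 tert-butyl (2R,5S,7S,8S,9R,10R,13E)-7-acetoxy-2-hydroxycleroda-3,13-dien-15-oate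
Conditions: NaBH4, CeCl3·7H2O, MeOH, −78 → −40 °C
Reagents that add atoms: none
Why: Luche 1,2-reduction, in which hydride attacks C2 from the open convex β face (C20 fills the concave face) to give the 2α-alcohol; this centre is erased in step 12, and enoate and acetate are untouched.

**Step 12**
Reactants: 18 tert-butyl (2R,5S,7S,8S,9R,10R,13E)-7-acetoxy-2-hydroxycleroda-3,13-dien-15-oate
Product: 21 (5S,7S,8S,9R,10R,13E)-7-acetoxy-2-hydroxy-3-oxocleroda-1,4(18),13-trien-15-oic acid, via allylic hydroperoxide 19 (not isolated), via tert-butyl ester diosphenol 20 (not isolated)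
Conditions: O2, tetraphenylporphyrin (cat.), visible light, CH2Cl2, −20 °C; then transfer into DMSO/(COCl)2 (4 equiv), CH2Cl2, −78 °C; Et3N, −78 → 0 °C; evaporate volatiles; TFA/CH2Cl2 1:4, 0 °C
Reagents that add atoms: dioxygen, O=O
Why: Proposed new method: singlet oxygen adds to C3 on the convex face and abstracts H from C18 (the methyl geminal to the bulky quaternary C5, the usual regiochemistry for allylic alcohols), forming the key C3–O bond and the C4=C18 alkene in 19; excess chlorodimethylsulfonium chloride then captures both the OH and the OOH group, and Et3N collapses the alkoxysulfonium to the C2 ketone and the so far undescribed peroxysulfonium to the C3 ketone with loss of DMSO, so the 2,3-dione enolises toward C1 to 20 and TFA frees the acid; the closest known reaction types are the Schenck ene reaction, the Kornblum–DeLaMare dehydration of acylated hydroperoxides and the Swern oxidation of 1,2-diols.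

**Compound list**
1 | 2,3-dimethylcyclohex-2-en-1-one | CC1=C(C)C(=O)CCC1 | starting material
2 | (1R)-2,3-dimethylcyclohex-2-en-1-ol | O[C@@H]1CCCC(C)=C1C | intermediate
3 | butyl vinyl ether | C=COCCCC | starting material
4 | (1R)-2,3-dimethylcyclohex-2-en-1-yl vinyl ether | C=CO[C@@H]1CCCC(C)=C1C | intermediate
5 | 2-[(1R)-1,2-dimethylcyclohex-2-en-1-yl]acetaldehyde | O=CC[C@]1(C)C(C)=CCCC1 | intermediate
6 | (2R)-but-3-yn-2-ol | C[C@@H](O)C#C | starting material
7 | (2R)-but-3-yn-2-yl methanesulfonate | C[C@@H](OS(C)(=O)=O)C#C | intermediate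
8 | (P)-buta-1,2-dien-1-ylindium iodide methanesulfonate | [H]C(C)=[C@]=C([H])[In](I)OS(C)(=O)=O | intermediate
9 | (2R,3S)-1-[(1R)-1,2-dimethylcyclohex-2-en-1-yl]-3-methylpent-4-yn-2-ol | C#C[C@H](C)[C@H](O)C[C@]1(C)C(C)=CCCC1 | intermediate
10 | (2S,3S)-1-[(1R)-1,2-dimethylcyclohex-2-en-1-yl]-3-methylpent-4-yn-2-yl acetate | C#C[C@H](C)[C@@H](OC(C)=O)C[C@]1(C)C(C)=CCCC1 | intermediate
11 | (2S,3S)-1-[(1R)-1,2-dimethyl-4-oxocyclohex-2-en-1-yl]-3-methylpent-4-yn-2-yl acetate | C#C[C@H](C)[C@@H](OC(C)=O)C[C@]1(C)C(C)=CC(=O)CC1 | intermediate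
12 | (2S,3S)-1-[(1S)-1,2-dimethyl-4-oxocyclohexa-2,5-dien-1-yl]-3-methylpent-4-yn-2-yl acetate | C#C[C@H](C)[C@@H](OC(C)=O)C[C@]1(C)C(C)=CC(=O)C=C1 | intermediate
13 | (5S,7S,8S,10R)-7-acetoxy-4,5,8-trimethyl-9-methylidene-cis-decal-3-en-2-one | CC1=CC(=O)C[C@@H]2C(=C)[C@H](C)[C@@H](OC(C)=O)C[C@]12C | intermediate
14 | methyl vinyl ketone | C=CC(C)=O | starting material
15 | (5S,7S,8S,9R,10R)-7-acetoxy-4,5,8,9-tetramethyl-9-(3-oxobutyl)-cis-decal-3-en-2-one | CC1=CC(=O)C[C@@H]2[C@@](C)(CCC(C)=O)[C@H](C)[C@@H](OC(C)=O)C[C@]12C | intermediate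
16 | tert-butyl 2-(diethoxyphosphoryl)acetate | CCOP(=O)(CC(=O)OC(C)(C)C)OCC | starting material
17 | tert-butyl (5S,7S,8S,9R,10R,13E)-7-acetoxy-2-oxocleroda-3,13-dien-15-oate | CC1=CC(=O)C[C@@H]2[C@@](C)(CC/C(C)=C/C(=O)OC(C)(C)C)[C@H](C)[C@@H](OC(C)=O)C[C@]12C | intermediate
18 | tert-butyl (2R,5S,7S,8S,9R,10R,13E)-7-acetoxy-2-hydroxycleroda-3,13-dien-15-oate | CC1=C[C@H](O)C[C@@H]2[C@@](C)(CC/C(C)=C/C(=O)OC(C)(C)C)[C@H](C)[C@@H](OC(C)=O)C[C@]12C | intermediate
19 | tert-butyl (2R,3R,5S,7S,8S,9R,10R,13E)-7-acetoxy-3-hydroperoxy-2-hydroxycleroda-4(18),13-dien-15-oate | C=C1[C@@H](OO)[C@H](O)C[C@@H]2[C@@](C)(CC/C(C)=C/C(=O)OC(C)(C)C)[C@H](C)[C@@H](OC(C)=O)C[C@]12C | intermediate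
20 | tert-butyl (5S,7S,8S,9R,10R,13E)-7-acetoxy-2-hydroxy-3-oxocleroda-1,4(18),13-trien-15-oate | C=C1C(=O)C(O)=C[C@@H]2[C@@](C)(CC/C(C)=C/C(=O)OC(C)(C)C)[C@H](C)[C@@H](OC(C)=O)C[C@]12C | intermediate
21 | (5S,7S,8S,9R,10R,13E)-7-acetoxy-2-hydroxy-3-oxocleroda-1,4(18),13-trien-15-oic acid (CNP0192653.1) | C=C1C(=O)C(O)=C[C@@H]2[C@@](C)(CC/C(C)=C/C(=O)O)[C@H](C)[C@@H](OC(C)=O)C[C@]12C | target

**Step count and risks**
Total step count: 12. Longest linear sequence: 11 (steps 1, 2 and 4–12; step 3 is a one-step branch).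

The three steps most likely to fail are 5, 8 and 12.

*Step 5.* The SN2 displacement takes place at a carbinol flanked by a neopentyl-type CH2 and a branched propargylic carbon, so it may stall or lead to elimination.
- The fallback sets out from aldehyde 5 and avoids the inversion altogether.
- Commercial enantiopure but-3-yn-2-ol is mesylated to but-3-yn-2-yl methanesulfonate F1.
- F1 is displaced anti-SN2′ with Bu3SnLi/CuBr·SMe2 to give tributyl(buta-1,2-dien-1-yl)stannane F2.
- F2 (enantiomer chosen for the configuration of F3) is added to 5 with BF3·OEt2 at −78 °C. The open transition state favours the syn adduct, giving the (2S,3S)-alcohol F3.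
- Ac2O/pyridine then returns the material to the route at acetate 10.

*Step 8.* A terminal alkyne can oligomerise on zerovalent nickel, and six-membered ring closure is slower than five-membered.
- The fallback sets out from dienone 12 and uses a radical chain instead of metal catalysis.
- Slow addition of Bu3SnH/AIBN in benzene at 80 °C adds a stannyl radical to the alkyne terminus.
- The resulting vinyl radical closes 6-exo onto C10 to give the exocyclic vinylstannane F4.
- Protodestannylation with HCl in CH2Cl2 returns to the route at 13.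

*Step 12.* This is the proposed new step. The peroxysulfonium collapse is unproven, and the hydroperoxide could react with the sulfonium reagent in other ways.
- The fallback sets out from allylic alcohol 18 and uses only known reactions.
- Photooxygenation is run as before, and hydroperoxide 19 is reduced with PPh3.
- The 2,3-diol F5 is isolated and then oxidised twice with DMSO/(CF3CO)2O/Et3N, a known conversion of 1,2-diols to 1,2-diones.
- This returns to the route at ester 20, which is cleaved with TFA to give 21.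

**Further compounds**
F1 | step 5 | but-3-yn-2-yl methanesulfonate (one enantiomer; F1 and F2 drawn without their configuration) | CC(OS(C)(=O)=O)C#C
F2 | step 5 | tributyl(buta-1,2-dien-1-yl)stannane | [H]C(C)=C=C([H])[Sn](CCCC)(CCCC)CCCC
F3 | step 5 | (2S,3S)-1-[(1R)-1,2-dimethylcyclohex-2-en-1-yl]-3-methylpent-4-yn-2-ol | C#C[C@H](C)[C@@H](O)C[C@]1(C)C(C)=CCCC1
F4 | step 8 | (5S,7S,8S,10S)-7-acetoxy-4,5,8-trimethyl-9-[(tributylstannyl)methylidene]-cis-decal-3-en-2-one (E/Z mixture) | CC1=CC(=O)C[C@@H]2C(=C[Sn](CCCC)(CCCC)CCCC)[C@H](C)[C@@H](OC(C)=O)C[C@]12C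
F5 | step 12 | tert-butyl (2R,3R,5S,7S,8S,9R,10R,13E)-7-acetoxy-2,3-dihydroxycleroda-4(18),13-dien-15-oate | C=C1[C@@H](O)[C@H](O)C[C@@H]2[C@@](C)(CC/C(C)=C/C(=O)OC(C)(C)C)[C@H](C)[C@@H](OC(C)=O)C[C@]12C
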